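**Strategy.** The cyclohexane ring (C5 to C10) is closed last from an open chain. The target holds two retrons side by side: the γ,δ-unsaturated carbonyl unit C2=C1–C10–C9–C8(O) and the homoallylic alcohol unit C8(O)–C7–C11. A Z-allyl vinyl ether that carries a C4 ketone, a C6 silyl ether and a prenyl-type C7=C11 alkene is therefore heated: Claisen rearrangement forges C9–C10 with the quaternary centre and its vinyl group, and the aldehyde so unveiled closes C7–C8 by a carbonyl-ene reaction. The chain comes from a syn-aldol reaction; C5 is equilibrated afterwards, then the ketone becomes the methylene group and the lactone is formed.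

Key step: step 10

Remark: atoms are numbered as in elemanolides: C1=C2 is the vinyl group on C10, C3=C4(C15) the propenyl unit on C5, C5 to C10 the ring, C11(C13)–C12 the three-carbon unit on C7, C14 the methyl group on C10, primed atoms the acyl side chain on O8; descriptors in brackets use this numbering.

Assumption: (+)-Ipc2BOTf (from (−)-α-pinene) is taken to deliver the (5R,6S) syn-aldol; should its sense prove opposite, the enantiomeric reagent is used and nothing else changes.

Step 1
Reactants: 1 tert-butyl(oxiran-2-ylmethoxy)diphenylsilane (racemic); 2 ethyl prop-2-ynoate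
Product: 4 ethyl 6-[(tert-butyldiphenylsilyl)oxy]-5-hydroxyhex-2-ynoate (racemic), via lithium acetylide 3 (not isolated)
Conditions: n-BuLi, THF, −78 °C; then BF3·OEt2, 1, −78 °C
Reagents that add atoms: none
Why: The acetylide of 2 opens the BF3-activated epoxide at its unsubstituted carbon (Lewis-acid-promoted epoxide alkynylation), and no lasting stereocenter is set because the carbinol later becomes the C4 ketone.

Step 2
Reactants: 4
Product: 5 ethyl 6-[(tert-butyldiphenylsilyl)oxy]-5-[(triethylsilyl)oxy]hex-2-ynoate (racemic)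
Conditions: Et3SiCl, imidazole, DMF, 0 °C to rt
Reagents that add atoms: chlorotriethylsilane, CC[Si](Cl)(CC)CC
Why: Silyl ether protection of the secondary alcohol keeps it from lactonising onto the Z-enoate of the next step and can later be removed beside the primary tert-butyldiphenylsilyl ether.

Step 3
Reactants: 5
Product: 6 ethyl (2Z)-6-[(tert-butyldiphenylsilyl)oxy]-3-methyl-5-[(triethylsilyl)oxy]hex-2-enoate (racemic)
Conditions: Me2CuLi, THF, −78 °C; NH4Cl (aq), −78 °C
Reagents that add atoms: Me2CuLi, [Li+].C[Cu-]C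
Why: Syn-carbocupration (conjugate addition) of the ynoate with cold protonation places the new methyl group (C14) trans to the ester, so the Z-enoate with C5 and C2 cis should result.

Step 4
Reactants: 6
Product: 7 (2Z)-6-[(tert-butyldiphenylsilyl)oxy]-3-methyl-5-[(triethylsilyl)oxy]hex-2-en-1-ol (racemic)
Conditions: i-Bu2AlH, CH2Cl2, −78 °C
Reagents that add atoms: none
Why: 1,2-Reduction of the enoate gives the allylic alcohol without touching the Z-alkene or the silyl ethers.

Step 5
Reactants: 7; 8 ethoxyethene (ethyl vinyl ether)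
Product: 9 (4Z)-1-[(tert-butyldiphenylsilyl)oxy]-6-(ethenyloxy)-4-methyl-2-[(triethylsilyl)oxy]hex-4-ene (racemic)
Conditions: Hg(OAc)2 (cat.), 8 as solvent, reflux
Reagents that add atoms: none
Why: Hg(OAc)2-catalysed transetherification with excess 8 converts the only free hydroxyl group into the vinyl ether and so brings in C8 and C9.

Step 6
Reactants: 9
Product: 10 (4Z)-1-[(tert-butyldiphenylsilyl)oxy]-6-(ethenyloxy)-4-methylhex-4-en-2-ol (racemic)
Conditions: Bu4NF (1.05 equiv), THF, 0 °C
Reagents that add atoms: none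
Why: Fluoride desilylation should cleave the secondary triethylsilyl ether much faster than the primary tert-butyldiphenylsilyl ether, and the vinyl ether is stable to these basic conditions.

Step 7
Reactants: 10
Product: 11 (4Z)-1-[(tert-butyldiphenylsilyl)oxy]-6-(ethenyloxy)-4-methylhex-4-en-2-one
Conditions: Dess–Martin periodinane, NaHCO3, CH2Cl2, 0 °C
Reagents that add atoms: none
Why: Buffered Dess–Martin oxidation gives the β,γ-unsaturated ketone under non-basic conditions that should avoid migration of the Z-alkene into conjugation and spare the vinyl ether.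

Step 8
Reactants: 11; 12 3-methylbut-2-enal
Product: 14 (3R,4S)-1-[(tert-butyldiphenylsilyl)oxy]-3-[(2Z)-4-(ethenyloxy)but-2-en-2-yl]-4-hydroxy-6-methylhept-5-en-2-one (5R,6S), via enol borinate 13 (not isolated)
Conditions: (+)-Ipc2BOTf, i-Pr2NEt, CH2Cl2, −78 °C; then 12; H2O2, MeOH, pH 7 buffer
Reagents that add atoms: none
Why: Enolisation toward the allylically activated C5 gives the Z-enol borinate, whose Zimmerman–Traxler chair aldol addition sets the syn C5/C6 relationship while the isopinocampheyl groups select the aldehyde face (reagent-controlled boron aldol reaction).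

Step 9
Reactants: 14
Product: 15 (3R,4S)-1-[(tert-butyldiphenylsilyl)oxy]-3-[(2Z)-4-(ethenyloxy)but-2-en-2-yl]-6-methyl-4-[(triethylsilyl)oxy]hept-5-en-2-one (5R,6S)
Conditions: Et3SiCl, imidazole, DMF, rt
Reagents that add atoms: chlorotriethylsilane, CC[Si](Cl)(CC)CC
Why: Silyl ether protection of the allylic C6 hydroxyl group blocks retro-aldol cleavage and makes the C6 branch the large group that steers the next step.

Step 10
Reactants: 15
Product: 17 2-[(tert-butyldiphenylsilyl)oxy]-1-[(1R,2S,4S,5R,6S)-2-ethenyl-4-hydroxy-2-methyl-5-(prop-1-en-2-yl)-6-[(triethylsilyl)oxy]cyclohexyl]ethan-1-one (5R,6S,7R,8S,10S; acyl group axial), via aldehyde 16 (not isolated)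
Conditions: PhMe, 140 °C then 180 °C, sealed tube
Reagents that add atoms: none
Why: On heating, the allyl vinyl ether undergoes a chair-like Claisen [3,3]-rearrangement that forms C9–C10 and unveils aldehyde 16, whose formyl group then adds to the prenyl-type C7=C11 alkene in an intramolecular type-one carbonyl-ene reaction that forms C7–C8; the closest known reactions are the Claisen rearrangement of neryl vinyl ether and the thermal cyclisation of citronellal to isopulegol. The six-membered carbocycle (C5 to C10) closes in a 6-exo sense through a chair with hydrogen transfer from the C11 methyl group trans to C6, which leaves C11=C13 exocyclic. C10 is controlled by 1,3-allylic strain in the Z-alkene, which holds H5 in the alkene plane toward C2 so that C9 bonds to the face opposite the large C6 branch; with the 5R (syn-aldol) precursor this is the face that gives 10S. C7 and C8 follow from the chair in which the C6 silyloxy group, the isopropenyl group and the forming C8–O bond are equatorial, an axial C8–O bond being disfavoured by the axial C14 methyl group. The step needs face selectivity at C10 and chemoselective ene closure at C7: the Z-geometry secures the first, and the second is secured because the only other unsaturated groups near the aldehyde are the C4 ketone and the vinyl group, neither of which can act as an ene donor.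

Step 11
Reactants: 18 methyl (2R)-3-hydroxy-2-methylpropanoate
Product: 19 methyl (2R)-3-[(tert-butyldiphenylsilyl)oxy]-2-methylpropanoate
Conditions: t-BuPh2SiCl, imidazole, DMF, rt
Reagents that add atoms: tert-butylchlorodiphenylsilane, CC(C)(C)[Si](Cl)(c1ccccc1)c1ccccc1
Why: Silyl ether protection of the primary alcohol leaves the stereocenter untouched.

Step 12
Reactants: 19
Product: 20 (2R)-3-[(tert-butyldiphenylsilyl)oxy]-2-methylpropanoic acid
Conditions: LiOH, THF/H2O, 0 °C; then HCl (aq) to pH 3
Reagents that add atoms: LiOH, [Li+].[OH-]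
Why: Cold saponification of the methyl ester should proceed without epimerisation of the α-methyl center or loss of the silyl ether.

Step 13
Reactants: 17; 20
Product: 21 O8-[(2R)-3-(tert-butyldiphenylsilyloxy)-2-methylpropanoyl] ester of 17 (5R,6S,7R,8S,10S,2′R)
Conditions: DCC, DMAP, CH2Cl2, 0 °C to rt
Reagents that add atoms: none
Why: Steglich esterification acylates the only free hydroxyl group (equatorial C8–OH) with retention at C8 and C2′, and it also prevents any hemiketal between O8 and the C4 ketone.

Step 14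
Reactants: 21
Product: 22 C5 epimer of 21 with the acyl group equatorial (5S,6S,7R,8S,10S,2′R)
Conditions: DBU, PhMe, 60 °C
Reagents that add atoms: none
Why: Base-mediated epimerisation through the C4 enolate should move the acyl group at C5 from the axial to the equatorial position and relieve two 1,3-diaxial contacts, the equatorial C6 silyloxy group lying in the nodal plane of the enolate so that it is not expelled; unchanged 21 is resubmitted.

Step 15
Reactants: 22
Product: 23 12-hydroxy derivative of 22 in which C7 carries a 3-hydroxyprop-1-en-2-yl group (5S,6S,7R,8S,10S,2′R)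
Conditions: SeO2 (cat.), t-BuOOH, CH2Cl2, rt
Reagents that add atoms: selenium dioxide, O=[Se]=O; tert-butyl hydroperoxide, CC(C)(C)OO
Why: SeO2-catalysed allylic oxidation (ene reaction then [2,3]-shift) hydroxylates the methyl group of the isopropenyl unit, the vinyl group having no allylic hydrogen, and any over-oxidised enal converges in step 17.

Step 16
Reactants: 23
Product: 24 6,12-diol formed from 23 by loss of the triethylsilyl group (5S,6S,7S,8S,10S,2′R; the C7 descriptor changes by priority only)
Conditions: PPTS, MeOH, rt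
Reagents that add atoms: none
Why: Mild acid-catalysed methanolysis removes the secondary triethylsilyl ether and should leave both primary tert-butyldiphenylsilyl ethers.

Step 17
Reactants: 24
Product: 27 trans-fused 11(13)-en-12,6-olide that still carries the C4 ketone (5S,6S,7R,8S,10S,2′R), via enal 25 (not isolated), via lactol 26 (not isolated)
Conditions: MnO2, CH2Cl2, rt
Reagents that add atoms: none
Why: MnO2 oxidises only the allylic alcohol to the enal, which is trapped by the C6 hydroxyl group as the lactol and oxidised on to the α-methylene-γ-lactone (oxidative lactonisation); O8 is blocked as the ester, so only the 6,12-lactone can form.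

Step 18
Reactants: 27
Product: 28 15,3′-bis-O-(tert-butyldiphenylsilyl)-11,13-didehydro derivative of the target with the C3=C4 methylene group in place (5R,6R,7R,8S,10S,2′R)
Conditions: Zn, CH2Br2, TiCl4, THF/CH2Cl2, 0 °C to rt
Reagents that add atoms: dibromomethane, BrCBr
Why: Takai–Lombardo methylenation converts the hindered, enolisable C4 ketone into the exocyclic alkene under non-basic conditions that should leave C5, both esters and the lactone untouched.

Step 19
Reactants: 28
Product: 29 15,3′-bis-O-(tert-butyldiphenylsilyl) ether of the target (5R,6R,7R,8S,10S,11S,2′R)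
Conditions: NaBH4, MeOH, 0 °C
Reagents that add atoms: none
Why: Conjugate reduction of the α-methylene lactone by NaBH4 with protonation of the lactone enolate from the less hindered face should give the 11S (11α-methyl) epimer, which is also the thermodynamically preferred one.

Step 20
Reactants: 29
Product: 30 CNP0580343.1 (5R,6R,7R,8S,10S,11S,2′R)
Conditions: HF·pyridine, pyridine, THF, 0 °C to rt
Reagents that add atoms: none
Why: Fluoride desilylation removes both primary tert-butyldiphenylsilyl ethers under buffered conditions that should not open the lactone or shift the acyl group.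

**Compound list**

1 | tert-butyl(oxiran-2-ylmethoxy)diphenylsilane (racemic) | CC(C)(C)[Si](OCC1CO1)(c1ccccc1)c1ccccc1 | starting material
2 | ethyl prop-2-ynoate | CCOC(=O)C#C | starting material
3 | ethyl 3-lithioprop-2-ynoate | CCOC(=O)C#C[Li] | intermediate
4 | ethyl 6-[(tert-butyldiphenylsilyl)oxy]-5-hydroxyhex-2-ynoate (racemic) | CCOC(=O)C#CCC(O)CO[Si](c1ccccc1)(c1ccccc1)C(C)(C)C | intermediate
5 | ethyl 6-[(tert-butyldiphenylsilyl)oxy]-5-[(triethylsilyl)oxy]hex-2-ynoate (racemic) | CCOC(=O)C#CCC(O[Si](CC)(CC)CC)CO[Si](c1ccccc1)(c1ccccc1)C(C)(C)C | intermediate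
6 | ethyl (2Z)-6-[(tert-butyldiphenylsilyl)oxy]-3-methyl-5-[(triethylsilyl)oxy]hex-2-enoate (racemic) | CCOC(=O)/C=C(C)\CC(O[Si](CC)(CC)CC)CO[Si](c1ccccc1)(c1ccccc1)C(C)(C)C | intermediate
7 | (2Z)-6-[(tert-butyldiphenylsilyl)oxy]-3-methyl-5-[(triethylsilyl)oxy]hex-2-en-1-ol (racemic) | OC/C=C(C)\CC(O[Si](CC)(CC)CC)CO[Si](c1ccccc1)(c1ccccc1)C(C)(C)C | intermediate
8 | ethoxyethene | CCOC=C | starting material
9 | (4Z)-1-[(tert-butyldiphenylsilyl)oxy]-6-(ethenyloxy)-4-methyl-2-[(triethylsilyl)oxy]hex-4-ene (racemic) | C=COC/C=C(C)\CC(O[Si](CC)(CC)CC)CO[Si](c1ccccc1)(c1ccccc1)C(C)(C)C | intermediate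
10 | (4Z)-1-[(tert-butyldiphenylsilyl)oxy]-6-(ethenyloxy)-4-methylhex-4-en-2-ol (racemic) | C=COC/C=C(C)\CC(O)CO[Si](c1ccccc1)(c1ccccc1)C(C)(C)C | intermediate
11 | (4Z)-1-[(tert-butyldiphenylsilyl)oxy]-6-(ethenyloxy)-4-methylhex-4-en-2-one | C=COC/C=C(C)\CC(=O)CO[Si](c1ccccc1)(c1ccccc1)C(C)(C)C | intermediate
12 | 3-methylbut-2-enal | CC(C)=CC=O | starting material
13 | (Z)-enol bis(isopinocampheyl)borinate of 11 | C[C@@H]1[C@H](C[C@H]2C[C@@H]1C2(C)C)B([C@H]3C[C@H]4C[C@@H]([C@@H]3C)C4(C)C)O/C(CO[Si](c5ccccc5)(c6ccccc6)C(C)(C)C)=C\C(C)=C/COC=C | intermediate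
14 | (3R,4S)-1-[(tert-butyldiphenylsilyl)oxy]-3-[(2Z)-4-(ethenyloxy)but-2-en-2-yl]-4-hydroxy-6-methylhept-5-en-2-one (5R,6S) | CC(C)=C[C@H](O)[C@@H](/C(C)=C\COC=C)C(=O)CO[Si](c1ccccc1)(c1ccccc1)C(C)(C)C | intermediate
15 | 4-O-triethylsilyl ether of 14 (5R,6S) | CC(C)=C[C@H](O[Si](CC)(CC)CC)[C@@H](/C(C)=C\COC=C)C(=O)CO[Si](c1ccccc1)(c1ccccc1)C(C)(C)C | intermediate
16 | (3S,4R,5S)-4-{[(tert-butyldiphenylsilyl)oxy]acetyl}-3-ethenyl-3,7-dimethyl-5-[(triethylsilyl)oxy]oct-6-enal (5R,6S,10S) | C=C[C@](C)(CC=O)[C@@H](C(=O)CO[Si](c1ccccc1)(c1ccccc1)C(C)(C)C)[C@@H](O[Si](CC)(CC)CC)C=C(C)C | intermediate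
17 | 2-[(tert-butyldiphenylsilyl)oxy]-1-[(1R,2S,4S,5R,6S)-2-ethenyl-4-hydroxy-2-methyl-5-(prop-1-en-2-yl)-6-[(triethylsilyl)oxy]cyclohexyl]ethan-1-one (5R,6S,7R,8S,10S) | C=C[C@]1(C)C[C@H](O)[C@@H](C(C)=C)[C@H](O[Si](CC)(CC)CC)[C@@H]1C(=O)CO[Si](c2ccccc2)(c3ccccc3)C(C)(C)C | intermediate
18 | methyl (2R)-3-hydroxy-2-methylpropanoate | COC(=O)[C@H](C)CO | starting material
19 | methyl (2R)-3-[(tert-butyldiphenylsilyl)oxy]-2-methylpropanoate | COC(=O)[C@H](C)CO[Si](c1ccccc1)(c1ccccc1)C(C)(C)C | intermediate
20 | (2R)-3-[(tert-butyldiphenylsilyl)oxy]-2-methylpropanoic acid | OC(=O)[C@H](C)CO[Si](c1ccccc1)(c1ccccc1)C(C)(C)C | intermediate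
21 | O8-[(2R)-3-(tert-butyldiphenylsilyloxy)-2-methylpropanoyl] ester of 17 (5R,6S,7R,8S,10S,2′R) | C=C[C@]1(C)C[C@H](OC(=O)[C@H](C)CO[Si](c2ccccc2)(c3ccccc3)C(C)(C)C)[C@@H](C(C)=C)[C@H](O[Si](CC)(CC)CC)[C@@H]1C(=O)CO[Si](c4ccccc4)(c5ccccc5)C(C)(C)C | intermediate
22 | C5 epimer of 21 with the acyl group equatorial (5S,6S,7R,8S,10S,2′R) | C=C[C@]1(C)C[C@H](OC(=O)[C@H](C)CO[Si](c2ccccc2)(c3ccccc3)C(C)(C)C)[C@@H](C(C)=C)[C@H](O[Si](CC)(CC)CC)[C@H]1C(=O)CO[Si](c4ccccc4)(c5ccccc5)C(C)(C)C | intermediate
23 | 12-hydroxy derivative of 22 (5S,6S,7R,8S,10S,2′R) | C=C[C@]1(C)C[C@H](OC(=O)[C@H](C)CO[Si](c2ccccc2)(c3ccccc3)C(C)(C)C)[C@@H](C(=C)CO)[C@H](O[Si](CC)(CC)CC)[C@H]1C(=O)CO[Si](c4ccccc4)(c5ccccc5)C(C)(C)C | intermediate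
24 | 6,12-diol from 23 (5S,6S,7S,8S,10S,2′R) | C=C[C@]1(C)C[C@H](OC(=O)[C@H](C)CO[Si](c2ccccc2)(c3ccccc3)C(C)(C)C)[C@@H](C(=C)CO)[C@H](O)[C@H]1C(=O)CO[Si](c4ccccc4)(c5ccccc5)C(C)(C)C | intermediate
25 | 12-aldehyde of 24 (5S,6S,7S,8S,10S,2′R) | C=C[C@]1(C)C[C@H](OC(=O)[C@H](C)CO[Si](c2ccccc2)(c3ccccc3)C(C)(C)C)[C@@H](C(=C)C=O)[C@H](O)[C@H]1C(=O)CO[Si](c4ccccc4)(c5ccccc5)C(C)(C)C | intermediate
26 | 6,12-lactol of 25 (5S,6S,7R,8S,10S,2′R; C12 as a mixture) | C=C[C@]1(C)C[C@H](OC(=O)[C@H](C)CO[Si](c2ccccc2)(c3ccccc3)C(C)(C)C)[C@@H]6[C@H](OC(O)C6=C)[C@H]1C(=O)CO[Si](c4ccccc4)(c5ccccc5)C(C)(C)C | intermediate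
27 | trans-fused 11(13)-en-12,6-olide with the C4 ketone (5S,6S,7R,8S,10S,2′R) | C=C[C@]1(C)C[C@H](OC(=O)[C@H](C)CO[Si](c2ccccc2)(c3ccccc3)C(C)(C)C)[C@@H]6[C@H](OC(=O)C6=C)[C@H]1C(=O)CO[Si](c4ccccc4)(c5ccccc5)C(C)(C)C | intermediate
28 | 15,3′-bis-O-(tert-butyldiphenylsilyl)-11,13-didehydro derivative of the target (5R,6R,7R,8S,10S,2′R) | C=C[C@]1(C)C[C@H](OC(=O)[C@H](C)CO[Si](c2ccccc2)(c3ccccc3)C(C)(C)C)[C@@H]6[C@H](OC(=O)C6=C)[C@H]1C(=C)CO[Si](c4ccccc4)(c5ccccc5)C(C)(C)C | intermediate
29 | 15,3′-bis-O-(tert-butyldiphenylsilyl) ether of the target (5R,6R,7R,8S,10S,11S,2′R) | C=C[C@]1(C)C[C@H](OC(=O)[C@H](C)CO[Si](c2ccccc2)(c3ccccc3)C(C)(C)C)[C@@H]6[C@H](OC(=O)[C@H]6C)[C@H]1C(=C)CO[Si](c4ccccc4)(c5ccccc5)C(C)(C)C | intermediate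
30 | CNP0580343.1 (5R,6R,7R,8S,10S,11S,2′R) | C=C[C@]1(C)C[C@H](OC(=O)[C@H](C)CO)[C@@H]2[C@H](OC(=O)[C@H]2C)[C@H]1C(=C)CO | target

**Totals.** 20 steps in all; the longest linear sequence is 18 steps (steps 1 to 10 and 13 to 20, from 1 to 30); the side-chain acid 20 takes 2 steps.

**Steps most likely to fail**

Step 10 (key step). Enolisation at C5 of 15 before the sigmatropic shift would erode the facial control at C10, and the ene closure may stall or lose selectivity at the temperature it needs. The fallback sets out from 15: the Claisen rearrangement alone is run at 130 °C in PhMe and aldehyde 16 is isolated; the ring is then closed at −78 °C with Me2AlCl in CH2Cl2 (Lewis-acid-promoted carbonyl-ene reaction through the same chair), which comes back to the route at 17. No new compound is made (F0).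

Step 14. The equilibrium between the two C5 epimers may lie too close to unity, and prolonged base treatment may expel the C6 silyloxy group from the enolate. The fallback sets out from 21 and replaces equilibration by kinetic protonation: Me3SiOTf and Et3N in CH2Cl2 under equilibrating conditions should give the fully substituted trimethylsilyl enol ether F1; fluoride-triggered protonation (CsF, 2,6-di-tert-butylphenol, MeCN, 0 °C) should then deliver the proton to the α-face, opposite the axial C14 methyl group on the neighbouring carbon, and comes back to the route at 22.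

Step 8. Enolisation may compete toward C15, and reagent control by the isopinocampheyl groups may give only modest enantioselectivity with this α′-silyloxy ketone. The fallback sets out from 11 and 12: the dibutylboron enolate (Bu2BOTf, i-Pr2NEt, CH2Cl2, −78 °C) should give the racemic syn-aldol, that is 14 together with the enantiomer of 14 F2. A Sharpless kinetic resolution of this secondary allylic alcohol (Ti(O-i-Pr)4, L-(+)-diisopropyl tartrate, t-BuOOH, 4 Å molecular sieves, CH2Cl2, −20 °C) should then epoxidise F2 to the epoxy alcohol F3 and leave 14, which is separated and comes back to the route at 14.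

**Further compounds**

F0 | step 10 | none | none
F1 | step 14 | trimethylsilyl enol ether (C4=C5, either geometry) of 21 | C=C[C@]1(C)C[C@H](OC(=O)[C@H](C)CO[Si](c2ccccc2)(c3ccccc3)C(C)(C)C)[C@@H](C(C)=C)[C@H](O[Si](CC)(CC)CC)C1=C(O[Si](C)(C)C)CO[Si](c4ccccc4)(c5ccccc5)C(C)(C)C
F2 | step 8 | enantiomer of 14 (5S,6R) | CC(C)=C[C@@H](O)[C@H](/C(C)=C\COC=C)C(=O)CO[Si](c1ccccc1)(c1ccccc1)C(C)(C)C
F3 | step 8 | 7,11-epoxy alcohol formed from F2 | CC1(C)O[C@H]1[C@@H](O)[C@H](/C(C)=C\COC=C)C(=O)CO[Si](c2ccccc2)(c3ccccc3)C(C)(C)C
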